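The cyclopentane ring of the hydrindane is closed between its two oxygen-bearing carbons, C1 (beside ring-fusion carbon C7a, later the 2-methylbutanoate) and C2 (later the acetate). In the precursor both are carbonyl-level carbons of like polarity, an aldehyde on C7a and a nitrile on C3. SmI2 turns the aldehyde into a ketyl that adds 5-exo to the nitrile: one operation forms the ring, the C1 carbinol and a C2 ketone, so the vicinal oxygens emerge differentiated for their unlike esters. The cyano aldehyde, a pentasubstituted methylenecyclohexane, comes from an auxiliary-controlled Diels–Alder reaction followed by dihydroxylation.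

Key step: step 28

Remark: locants are those of the final hydrindane (five-membered ring C7a, C1, C2, C3, C3a; six-membered ring C3a, C4, C5, C6, C7, C7a) and are used for the cyclohexane precursors too. β is the face of H-3a, α the face of H-7a.

Step 1
Reactants: 1 3-[(4-methoxybenzyl)oxy]propanoic acid; 2 (R)-4-benzyl-1,3-oxazolidin-2-one
Product: 3 N-acyl oxazolidinone
Conditions: DCC, DMAP (cat.), CH2Cl2, 0 °C → rt
Reagents that add atoms: none
Why: Carbodiimide N-acylation attaches the Evans auxiliary without forming a stereocenter.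

Step 2
Reactants: 3 N-acyl oxazolidinone; 4 acetaldehyde
Product: 5 syn-aldol adduct
Conditions: Bu2BOTf, i-Pr2NEt, CH2Cl2, 0 °C; 4, −78 → 0 °C; H2O2, MeOH, pH 7 buffer
Reagents that add atoms: none
Why: Evans syn-aldol through the Z-boron enolate and a closed chair transition state, in which the (R)-auxiliary should set both new centers (2R,3S), the later C3 and side-chain carbinol.

Step 3
Reactants: 5 syn-aldol adduct
Product: 6 1,3-diol
Conditions: LiBH4, MeOH (1 equiv), THF, 0 °C
Reagents that add atoms: none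
Why: Reductive removal of the auxiliary gives the primary alcohol and leaves both stereocenters untouched.

Step 4
Reactants: 6 1,3-diol
Product: 7 β-hydroxy aldehyde
Conditions: TEMPO (cat.), PhI(OAc)2, CH2Cl2, rt
Reagents that add atoms: none
Why: Oxoammonium oxidation takes the primary hydroxyl in preference to the secondary one under non-epimerizing conditions.

Step 5
Reactants: 8 (diethoxyphosphoryl)acetic acid; 9 (S)-4-benzyl-1,3-oxazolidin-2-one
Product: 10 phosphonoacetyl oxazolidinone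
Conditions: DCC, DMAP (cat.), CH2Cl2, 0 °C → rt
Reagents that add atoms: none
Why: Carbodiimide N-acylation gives the olefination reagent that carries the Diels–Alder auxiliary.

Step 6
Reactants: 7 β-hydroxy aldehyde; 10 phosphonoacetyl oxazolidinone
Product: 11 E-enoyl oxazolidinone
Conditions: LiCl, i-Pr2NEt, MeCN, rt
Reagents that add atoms: none
Why: Masamune–Roush Horner–Wadsworth–Emmons olefination is E-selective and mild enough to spare the α-stereocenter and the free β-hydroxyl.

Step 7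
Reactants: 11 E-enoyl oxazolidinone
Product: 12 acetylated dienophile
Conditions: Ac2O, pyridine, DMAP (cat.), CH2Cl2, 0 °C
Reagents that add atoms: acetic anhydride, CC(=O)OC(C)=O
Why: Acetylation installs the side-chain acetate of the target at the outset.

Step 8
Reactants: 13 (R)-2-methylglycidol; 14 vinylmagnesium bromide
Product: 15 (S)-2-methylpent-4-ene-1,2-diol
Conditions: 14 (2.5 equiv), CuI (10 mol %), THF, −30 → 0 °C
Reagents that add atoms: none
Why: Copper-catalyzed Grignard opening at the unsubstituted epoxide carbon leaves the quaternary stereocenter, the later oxirane carbon, untouched.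

Step 9
Reactants: 15 (S)-2-methylpent-4-ene-1,2-diol
Product: 16 allyl dioxolane
Conditions: 2,2-dimethoxypropane, PPTS (cat.), CH2Cl2, rt
Reagents that add atoms: 2,2-dimethoxypropane, COC(C)(C)OC
Why: Ketal exchange protects the 1,2-diol as its acetonide.

Step 10
Reactants: 16 allyl dioxolane; 17 (E)-but-2-enal
Product: 18 E-enal
Conditions: 17 (5 equiv), second-generation Grubbs catalyst (3 mol %), CH2Cl2, 40 °C
Reagents that add atoms: none
Why: Olefin cross-metathesis of the terminal alkene with crotonaldehyde should give the E-enal.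

Step 11
Reactants: 18 E-enal
Product: 19 (1E,3E)-silyloxy diene
Conditions: TBSOTf, Et3N, Et2O, 0 °C
Reagents that add atoms: tert-butyldimethylsilyl triflate, CC(C)(C)[Si](C)(C)OS(=O)(=O)C(F)(F)F
Why: O-silylation and γ-deprotonation of the enal (soft enolization) give the silyl dienol ether with the bulky dioxolanyl group E.

Step 12
Reactants: 20 butane-2,3-dione; 21 tert-butyl (triphenylphosphoranylidene)acetate
Product: 22 tert-butyl (E)-3-methyl-4-oxopent-2-enoate
Conditions: CH2Cl2, rt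
Reagents that add atoms: none
Why: Wittig olefination of one carbonyl of the activated symmetrical dione with a stabilized ylide should place acetyl and ester trans.

Step 13
Reactants: 22 tert-butyl (E)-3-methyl-4-oxopent-2-enoate
Product: 23 (E)-3-methyl-4-oxopent-2-enoic acid
Conditions: CF3CO2H, CH2Cl2, 0 °C → rt
Reagents that add atoms: none
Why: Acidolysis of the tert-butyl ester frees the acid without touching the enone.

Step 14
Reactants: 12 acetylated dienophile; 19 (1E,3E)-silyloxy diene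
Product: 24 Diels–Alder adduct
Conditions: Me2AlCl (1.6 equiv), 19 (3 equiv), CH2Cl2, −78 → −30 °C
Reagents that add atoms: none
Why: Evans auxiliary-controlled Diels–Alder reaction, in which the aluminium-chelated s-cis acyl oxazolidinone is attacked on the face away from the benzyl group (setting C7a and C3a), while the endo mode, the E,E-diene and the silyloxy-terminus-to-α-carbon regiochemistry set C7 and C4.

Step 15
Reactants: 24 Diels–Alder adduct
Product: 25 primary alcohol
Conditions: NaBH4, THF–H2O (4:1), 0 °C → rt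
Reagents that add atoms: none
Why: Borohydride cleaves the N-acyl oxazolidinone reductively to the C1 carbinol and should spare the acetate.

Step 16
Reactants: 25 primary alcohol
Product: 26 TBDPS ether
Conditions: TBDPSCl, imidazole, CH2Cl2, rt
Reagents that add atoms: tert-butyl(chloro)diphenylsilane, CC(C)(C)[Si](Cl)(c1ccccc1)c1ccccc1
Why: Silylation masks the future aldehyde carbon C1 through the following oxidations.

Step 17
Reactants: 26 TBDPS ether
Product: 27 5α,6α-diol
Conditions: OsO4 (5 mol %), NMO, acetone–H2O (8:1), rt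
Reagents that add atoms: OsO4, O=[Os](=O)(=O)=O; N-methylmorpholine N-oxide, C[N+]1([O-])CCOCC1
Why: Upjohn dihydroxylation of the only alkene should occur anti to the pseudo-axial allylic 7β-silyloxy group and the 4β-substituent, giving the cis-diol on the α-face.

Step 18
Reactants: 27 5α,6α-diol; 28 (R)-2-methylbutanoic acid
Product: 31 5-O-(2-methylbutanoyl) ester, via acid chloride 29 (not isolated), via stannylene acetal 30 (not isolated)
Conditions: 28, (COCl)2, DMF (cat.), CH2Cl2, rt, evaporate; 27, Bu2SnO, toluene, reflux (−H2O); then 29, toluene, 0 °C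
Reagents that add atoms: oxalyl chloride, O=C(Cl)C(Cl)=O (chlorine in 29 only); Bu2SnO, CCCC[Sn](=O)CCCC (tin in 30 only)
Why: Acylation of a cis-diol through its dibutylstannylene acetal should go to the equatorial oxygen, here O5, leaving the axial 6-OH free.

Step 19
Reactants: 31 5-O-(2-methylbutanoyl) ester
Product: 32 6-O-allyl carbonate
Conditions: allyl chloroformate, pyridine, DMAP (cat.), CH2Cl2, 0 °C → rt
Reagents that add atoms: allyl chloroformate, C=CCOC(Cl)=O
Why: Carbonate formation masks the axial 6-OH with a group that is later removed under neutral conditions.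

Step 20
Reactants: 32 6-O-allyl carbonate
Product: 33 triol
Conditions: p-TsOH·H2O (10 mol %), MeOH, rt → 40 °C
Reagents that add atoms: none
Why: Acid-catalyzed methanolysis cleaves the dioxolane and the secondary TBS ether, while the TBDPS and PMB ethers, the esters and the carbonate should persist.

Step 21
Reactants: 33 triol
Product: 35 oxirane, via primary tosylate 34 (not isolated)
Conditions: TsCl, Et3N, Bu2SnO (5 mol %), CH2Cl2, 0 °C; then DBU, rt
Reagents that add atoms: p-toluenesulfonyl chloride, Cc1ccc(cc1)S(Cl)(=O)=O (sulfonyl group in 34 only)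
Why: Tin-catalyzed sulfonylation selects the primary hydroxyl of the 1,2-diol, and 3-exo-tet closure by the tertiary hydroxyl gives the (S)-2-methyloxirane with retention at the quaternary carbon.

Step 22
Reactants: 35 oxirane
Product: 36 C7 ketone
Conditions: Dess–Martin periodinane, pyridine, CH2Cl2, 0 °C → rt
Reagents that add atoms: none
Why: Dess–Martin oxidation of the only free hydroxyl proceeds under nearly neutral conditions that spare the α-centers and the epoxide.

Step 23
Reactants: 36 C7 ketone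
Product: 37 7-methylene compound
Conditions: Cp2TiMe2, toluene–THF, 65 °C, dark
Reagents that add atoms: dimethyltitanocene Cp2TiMe2, [CH3-].[CH3-].[Ti+4].c1cc[cH-]c1.c1cc[cH-]c1
Why: Petasis methylenation is non-basic, so C7a and C6 should not epimerize, the β-acyloxy group should not eliminate, and the ketone reacts ahead of the esters.

Step 24
Reactants: 37 7-methylene compound
Product: 38 side-chain primary alcohol
Conditions: DDQ, CH2Cl2–pH 7 buffer (10:1), 0 °C
Reagents that add atoms: none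
Why: Oxidative cleavage of the single PMB ether by DDQ frees the future C2 carbon under neutral conditions.

Step 25
Reactants: 38 side-chain primary alcohol
Product: 40 nitrile, via aldehyde 39 (not isolated)
Conditions: TEMPO (10 mol %), PhI(OAc)2, NH4OAc, MeCN–H2O (9:1), rt
Reagents that add atoms: ammonium acetate, CC(=O)[O-].[NH4+]
Why: One-pot oxoammonium oxidation to the aldehyde, condensation with ammonia and further oxidation of the N–H imine gives the nitrile without a base that could epimerize C3.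

Step 26
Reactants: 40 nitrile
Product: 41 C1 primary alcohol
Conditions: TBAF, AcOH, THF, 0 °C → rt
Reagents that add atoms: none
Why: Buffered fluoride removes the only silyl ether left.

Step 27
Reactants: 41 C1 primary alcohol
Product: 42 cyano aldehyde
Conditions: Dess–Martin periodinane, pyridine, CH2Cl2, 0 °C; used at once
Reagents that add atoms: none
Why: Neutral Dess–Martin oxidation gives the β,γ-unsaturated aldehyde without conjugation or epimerization at C7a.

Step 28
Reactants: 42 cyano aldehyde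
Product: 44 hydrindane ketol, via hydroxy imine 43 (not isolated)
Conditions: SmI2 (3 equiv), t-BuOH (2 equiv), THF (0.005 M), visible light, rt; then aq. NH4Cl, SiO2
Reagents that add atoms: water, O
Why: Proposed new method: SmI2 reduces the aldehyde by single-electron transfer to a samarium ketyl, which adds to the nitrile carbon (activated by coordination to trivalent samarium); a second electron transfer gives the N-metallated imine, which t-BuOH protonates to 43 and work-up hydrolyses to the ketone. The closest known reaction type is the SmI2-promoted reductive cyclization of cyano ketones to 2-hydroxycycloalkanones; the new element is the aldehyde-derived ketyl, whose cyclizations onto alkenes are well known. The cyclopentane closes in the 5-exo-dig mode. The only new stereocenter, C1, is controlled by the trans ring fusion: the bulky samarium-bound oxygen should take the pseudo-equatorial position syn to H-7a, giving the 1α-carbinol. The step needs chemoselective reduction of the aldehyde (esters, carbonate, epoxide and nitrile are not reduced by SmI2 here) and cyclization ahead of pinacol dimerization or over-reduction, which high dilution and the 1,5-relationship of the two carbons should secure.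

Step 29
Reactants: 44 hydrindane ketol; 28 (R)-2-methylbutanoic acid
Product: 45 1β-(2-methylbutanoyloxy) ketone
Conditions: 28, PPh3, DIAD, toluene, 0 °C → rt
Reagents that add atoms: none
Why: Mitsunobu esterification displaces the activated α-keto carbinol with inversion, turning the 1α-alcohol directly into the 1β-ester of the target.

Step 30
Reactants: 45 1β-(2-methylbutanoyloxy) ketone
Product: 46 2β-alcohol
Conditions: NaBH4, MeOH–THF, −40 °C
Reagents that add atoms: none
Why: Hydride should attack the C2 ketone from the open α-face, opposite the β-substituents on C1 and C3, giving the all-cis 2β-alcohol.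

Step 31
Reactants: 46 2β-alcohol
Product: 47 2β-acetate
Conditions: Ac2O, pyridine, DMAP (cat.), CH2Cl2, 0 °C, directly after step 30
Reagents that add atoms: acetic anhydride, CC(=O)OC(C)=O
Why: Prompt acetylation fixes the C2 oxygen before the neighbouring C1 ester can migrate.

Step 32
Reactants: 47 2β-acetate
Product: 48 6α-alcohol
Conditions: Pd(PPh3)4 (5 mol %), dimedone, THF, rt
Reagents that add atoms: none
Why: Zerovalent palladium ionizes the allyl carbonate (Tsuji–Trost), the allyl group passes to dimedone and CO2 is lost, all under neutral conditions that should not move the adjacent ester.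

Step 33
Reactants: 48 6α-alcohol; 23 (E)-3-methyl-4-oxopent-2-enoic acid
Product: 50 6-O-(3-methyl-4-oxopent-2-enoyl) ester, via mixed anhydride 49 (not isolated)
Conditions: 23, 2,4,6-trichlorobenzoyl chloride, Et3N, THF, rt; then 48, DMAP, toluene, rt
Reagents that add atoms: 2,4,6-trichlorobenzoyl chloride, O=C(Cl)c1c(Cl)cc(Cl)cc1Cl (aroyl group in 49 only)
Why: Yamaguchi esterification is strong enough for the hindered axial allylic alcohol and retains the C6 configuration.

Step 34
Reactants: 50 6-O-(3-methyl-4-oxopent-2-enoyl) ester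
Product: 51 CNP0282336.1
Conditions: (R)-2-methyl-CBS-oxazaborolidine (0.5 equiv), catecholborane, toluene, −78 °C
Reagents that add atoms: none
Why: Corey–Bakshi–Shibata 1,2-reduction of the only ketone, an enone with the alkenyl group as the large and methyl as the small substituent, should give the (S)-allylic alcohol under reagent control with the (R)-catalyst.

Compound list

1 | 3-[(4-methoxybenzyl)oxy]propanoic acid | OC(=O)CCOCc1ccc(OC)cc1 | starting material
2 | (R)-4-benzyl-1,3-oxazolidin-2-one | O=C1N[C@H](Cc2ccccc2)CO1 | starting material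
3 | (R)-4-benzyl-3-{3-[(4-methoxybenzyl)oxy]propanoyl}-1,3-oxazolidin-2-one | O=C(CCOCc1ccc(OC)cc1)N1[C@H](Cc2ccccc2)COC1=O | intermediate
4 | acetaldehyde | CC=O | starting material
5 | (R)-4-benzyl-3-[(2R,3S)-3-hydroxy-2-{[(4-methoxybenzyl)oxy]methyl}butanoyl]-1,3-oxazolidin-2-one | O=C([C@H](COCc1ccc(OC)cc1)[C@H](C)O)N1[C@H](Cc2ccccc2)COC1=O | intermediate
6 | (2R,3S)-2-{[(4-methoxybenzyl)oxy]methyl}butane-1,3-diol | OC[C@H](COCc1ccc(OC)cc1)[C@H](C)O | intermediate
7 | (2R,3S)-3-hydroxy-2-{[(4-methoxybenzyl)oxy]methyl}butanal | O=C[C@H](COCc1ccc(OC)cc1)[C@H](C)O | intermediate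
8 | (diethoxyphosphoryl)acetic acid | CCOP(=O)(OCC)CC(=O)O | starting material
9 | (S)-4-benzyl-1,3-oxazolidin-2-one | O=C1N[C@@H](Cc2ccccc2)CO1 | starting material
10 | (S)-4-benzyl-3-[(diethoxyphosphoryl)acetyl]-1,3-oxazolidin-2-one | CCOP(=O)(OCC)CC(=O)N1[C@@H](Cc2ccccc2)COC1=O | intermediate
11 | (S)-4-benzyl-3-[(2E,4R,5S)-5-hydroxy-4-{[(4-methoxybenzyl)oxy]methyl}hex-2-enoyl]-1,3-oxazolidin-2-one | O=C(/C=C/[C@H](COCc1ccc(OC)cc1)[C@H](C)O)N1[C@@H](Cc2ccccc2)COC1=O | intermediate
12 | (S)-4-benzyl-3-[(2E,4R,5S)-5-acetoxy-4-{[(4-methoxybenzyl)oxy]methyl}hex-2-enoyl]-1,3-oxazolidin-2-one (dienophile) | O=C(/C=C/[C@H](COCc1ccc(OC)cc1)[C@H](C)OC(C)=O)N1[C@@H](Cc2ccccc2)COC1=O | intermediate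
13 | (R)-(2-methyloxiran-2-yl)methanol ((R)-2-methylglycidol) | OC[C@]1(C)CO1 | starting material
14 | vinylmagnesium bromide | C=C[Mg]Br | starting material
15 | (S)-2-methylpent-4-ene-1,2-diol | C=CC[C@@](O)(C)CO | intermediate
16 | (S)-2,2,4-trimethyl-4-(prop-2-en-1-yl)-1,3-dioxolane | C=CC[C@@]1(C)COC(C)(C)O1 | intermediate
17 | (E)-but-2-enal (crotonaldehyde) | C/C=C/C=O | starting material
18 | (E)-4-[(S)-2,2,4-trimethyl-1,3-dioxolan-4-yl]but-2-enal | O=C/C=C/C[C@@]1(C)COC(C)(C)O1 | intermediate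
19 | tert-butyldimethylsilyl (1E,3E)-4-[(S)-2,2,4-trimethyl-1,3-dioxolan-4-yl]buta-1,3-dien-1-yl ether (diene) | CC(C)(C)[Si](C)(C)O/C=C/C=C/[C@@]1(C)COC(C)(C)O1 | intermediate
20 | butane-2,3-dione | CC(=O)C(C)=O | starting material
21 | tert-butyl (triphenylphosphoranylidene)acetate | CC(C)(C)OC(=O)C=P(c1ccccc1)(c1ccccc1)c1ccccc1 | starting material
22 | tert-butyl (E)-3-methyl-4-oxopent-2-enoate | CC(=O)/C(C)=C/C(=O)OC(C)(C)C | intermediate
23 | (E)-3-methyl-4-oxopent-2-enoic acid | CC(=O)/C(C)=C/C(=O)O | intermediate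
24 | Diels–Alder adduct: cyclohexene (C5=C6) with 7β-OTBS, 7aβ-carbonyl bound to N of (S)-4-benzyl-2-oxo-oxazolidine, 3aα-[(2R,3S)-3-acetoxy-1-(4-methoxybenzyloxy)butan-2-yl], 4β-[(S)-2,2,4-trimethyl-1,3-dioxolan-4-yl] | CC(C)(C)[Si](C)(C)O[C@@H]1[C@H](C(=O)N2[C@@H](Cc3ccccc3)COC2=O)[C@@H]([C@H](COCc2ccc(OC)cc2)[C@H](C)OC(C)=O)[C@H]([C@@]2(C)COC(C)(C)O2)C=C1 | intermediate
25 | as 24 with 7aβ-CH2OH in place of the acyl oxazolidinone | CC(C)(C)[Si](C)(C)O[C@@H]1[C@H](CO)[C@@H]([C@H](COCc2ccc(OC)cc2)[C@H](C)OC(C)=O)[C@H]([C@@]2(C)COC(C)(C)O2)C=C1 | intermediate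
26 | as 25 with 7aβ-CH2OTBDPS | CC(C)(C)[Si](C)(C)O[C@@H]1[C@H](CO[Si](c2ccccc2)(c2ccccc2)C(C)(C)C)[C@@H]([C@H](COCc2ccc(OC)cc2)[C@H](C)OC(C)=O)[C@H]([C@@]2(C)COC(C)(C)O2)C=C1 | intermediate
27 | 5α,6α-diol of 26 (cyclohexane; 5-OH equatorial, 6-OH axial) | CC(C)(C)[Si](C)(C)O[C@@H]1[C@H](CO[Si](c2ccccc2)(c2ccccc2)C(C)(C)C)[C@@H]([C@H](COCc2ccc(OC)cc2)[C@H](C)OC(C)=O)[C@H]([C@@]2(C)COC(C)(C)O2)[C@@H](O)[C@H]1O | intermediate
28 | (R)-2-methylbutanoic acid | CC[C@@H](C)C(=O)O | starting material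
29 | (R)-2-methylbutanoyl chloride (not isolated) | CC[C@@H](C)C(Cl)=O | intermediate
30 | 5,6-O-dibutylstannylene acetal of 27 (not isolated) | CC(C)(C)[Si](C)(C)O[C@@H]1[C@H](CO[Si](c2ccccc2)(c2ccccc2)C(C)(C)C)[C@@H]([C@H](COCc2ccc(OC)cc2)[C@H](C)OC(C)=O)[C@H]([C@@]2(C)COC(C)(C)O2)[C@@H](O[Sn]2(CCCC)CCCC)[C@H]1O2 | intermediate
31 | 5α-O-[(R)-2-methylbutanoyl] ester of 27, 6α-OH free | CC(C)(C)[Si](C)(C)O[C@@H]1[C@H](CO[Si](c2ccccc2)(c2ccccc2)C(C)(C)C)[C@@H]([C@H](COCc2ccc(OC)cc2)[C@H](C)OC(C)=O)[C@H]([C@@]2(C)COC(C)(C)O2)[C@@H](OC(=O)[C@H](C)CC)[C@H]1O | intermediate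
32 | 6α-O-allyloxycarbonyl derivative of 31 | CC(C)(C)[Si](C)(C)O[C@@H]1[C@H](CO[Si](c2ccccc2)(c2ccccc2)C(C)(C)C)[C@@H]([C@H](COCc2ccc(OC)cc2)[C@H](C)OC(C)=O)[C@H]([C@@]2(C)COC(C)(C)O2)[C@@H](OC(=O)[C@H](C)CC)[C@H]1OC(=O)OCC=C | intermediate
33 | triol: 32 with 7β-OH and 4β-[(S)-1,2-dihydroxypropan-2-yl] | O[C@@H]1[C@H](CO[Si](c2ccccc2)(c2ccccc2)C(C)(C)C)[C@@H]([C@H](COCc2ccc(OC)cc2)[C@H](C)OC(C)=O)[C@H]([C@@](O)(C)CO)[C@@H](OC(=O)[C@H](C)CC)[C@H]1OC(=O)OCC=C | intermediate
34 | primary p-toluenesulfonate of 33 (not isolated) | O[C@@H]1[C@H](CO[Si](c2ccccc2)(c2ccccc2)C(C)(C)C)[C@@H]([C@H](COCc2ccc(OC)cc2)[C@H](C)OC(C)=O)[C@H]([C@@](O)(C)COS(=O)(=O)c2ccc(C)cc2)[C@@H](OC(=O)[C@H](C)CC)[C@H]1OC(=O)OCC=C | intermediate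
35 | 7β-alcohol with 4β-[(S)-2-methyloxiran-2-yl] | O[C@@H]1[C@H](CO[Si](c2ccccc2)(c2ccccc2)C(C)(C)C)[C@@H]([C@H](COCc2ccc(OC)cc2)[C@H](C)OC(C)=O)[C@H]([C@@]2(C)CO2)[C@@H](OC(=O)[C@H](C)CC)[C@H]1OC(=O)OCC=C | intermediate
36 | C7 ketone from 35 | O=C1[C@H](CO[Si](c2ccccc2)(c2ccccc2)C(C)(C)C)[C@@H]([C@H](COCc2ccc(OC)cc2)[C@H](C)OC(C)=O)[C@H]([C@@]2(C)CO2)[C@@H](OC(=O)[C@H](C)CC)[C@H]1OC(=O)OCC=C | intermediate
37 | 7-methylene compound from 36 | C=C1[C@H](CO[Si](c2ccccc2)(c2ccccc2)C(C)(C)C)[C@@H]([C@H](COCc2ccc(OC)cc2)[C@H](C)OC(C)=O)[C@H]([C@@]2(C)CO2)[C@@H](OC(=O)[C@H](C)CC)[C@H]1OC(=O)OCC=C | intermediate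
38 | as 37 with 3aα-[(2R,3S)-3-acetoxy-1-hydroxybutan-2-yl] | C=C1[C@H](CO[Si](c2ccccc2)(c2ccccc2)C(C)(C)C)[C@@H]([C@H](CO)[C@H](C)OC(C)=O)[C@H]([C@@]2(C)CO2)[C@@H](OC(=O)[C@H](C)CC)[C@H]1OC(=O)OCC=C | intermediate
39 | aldehyde from 38 (not isolated) | C=C1[C@H](CO[Si](c2ccccc2)(c2ccccc2)C(C)(C)C)[C@@H]([C@H](C=O)[C@H](C)OC(C)=O)[C@H]([C@@]2(C)CO2)[C@@H](OC(=O)[C@H](C)CC)[C@H]1OC(=O)OCC=C | intermediate
40 | nitrile: 3aα-[(1R,2S)-2-acetoxy-1-cyanopropyl], 7aβ-CH2OTBDPS | C=C1[C@H](CO[Si](c2ccccc2)(c2ccccc2)C(C)(C)C)[C@@H]([C@H](C#N)[C@H](C)OC(C)=O)[C@H]([C@@]2(C)CO2)[C@@H](OC(=O)[C@H](C)CC)[C@H]1OC(=O)OCC=C | intermediate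
41 | as 40 with 7aβ-CH2OH | C=C1[C@H](CO)[C@@H]([C@H](C#N)[C@H](C)OC(C)=O)[C@H]([C@@]2(C)CO2)[C@@H](OC(=O)[C@H](C)CC)[C@H]1OC(=O)OCC=C | intermediate
42 | cyano aldehyde: as 40 with 7aβ-CHO | C=C1[C@H](C=O)[C@@H]([C@H](C#N)[C@H](C)OC(C)=O)[C@H]([C@@]2(C)CO2)[C@@H](OC(=O)[C@H](C)CC)[C@H]1OC(=O)OCC=C | intermediate
43 | trans-hydrindane 1α-hydroxy-2-imine (not isolated) | C=C1[C@@H]2[C@@H](O)C(=N)[C@H]([C@H](C)OC(C)=O)[C@H]2[C@H]([C@@]2(C)CO2)[C@@H](OC(=O)[C@H](C)CC)[C@H]1OC(=O)OCC=C | intermediate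
44 | trans-hydrindane ketol: 1α-OH, 2-oxo, 3β-[(S)-1-acetoxyethyl], 4β-[(S)-2-methyloxiran-2-yl], 5α-O-[(R)-2-methylbutanoyl], 6α-O-allyloxycarbonyl, 7-methylene | C=C1[C@@H]2[C@@H](O)C(=O)[C@H]([C@H](C)OC(C)=O)[C@H]2[C@H]([C@@]2(C)CO2)[C@@H](OC(=O)[C@H](C)CC)[C@H]1OC(=O)OCC=C | intermediate
45 | as 44 with 1β-O-[(R)-2-methylbutanoyl] | C=C1[C@@H]2[C@H](OC(=O)[C@H](C)CC)C(=O)[C@H]([C@H](C)OC(C)=O)[C@H]2[C@H]([C@@]2(C)CO2)[C@@H](OC(=O)[C@H](C)CC)[C@H]1OC(=O)OCC=C | intermediate
46 | 2β-alcohol from 45 | C=C1[C@@H]2[C@H](OC(=O)[C@H](C)CC)[C@H](O)[C@H]([C@H](C)OC(C)=O)[C@H]2[C@H]([C@@]2(C)CO2)[C@@H](OC(=O)[C@H](C)CC)[C@H]1OC(=O)OCC=C | intermediate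
47 | 2β-acetate of 46 | C=C1[C@@H]2[C@H](OC(=O)[C@H](C)CC)[C@H](OC(C)=O)[C@H]([C@H](C)OC(C)=O)[C@H]2[C@H]([C@@]2(C)CO2)[C@@H](OC(=O)[C@H](C)CC)[C@H]1OC(=O)OCC=C | intermediate
48 | 6α-alcohol from 47 | C=C1[C@@H]2[C@H](OC(=O)[C@H](C)CC)[C@H](OC(C)=O)[C@H]([C@H](C)OC(C)=O)[C@H]2[C@H]([C@@]2(C)CO2)[C@@H](OC(=O)[C@H](C)CC)[C@H]1O | intermediate
49 | (E)-3-methyl-4-oxopent-2-enoic 2,4,6-trichlorobenzoic anhydride (not isolated) | CC(=O)/C(C)=C/C(=O)OC(=O)c1c(Cl)cc(Cl)cc1Cl | intermediate
50 | 6α-O-[(E)-3-methyl-4-oxopent-2-enoyl] ester of 48 | C=C1[C@@H]2[C@H](OC(=O)[C@H](C)CC)[C@H](OC(C)=O)[C@H]([C@H](C)OC(C)=O)[C@H]2[C@H]([C@@]2(C)CO2)[C@@H](OC(=O)[C@H](C)CC)[C@H]1OC(=O)/C=C(\C)C(C)=O | intermediate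
51 | CNP0282336.1: trans-fused 7-methylenehydrindane (H-3a β, H-7a α) with 1β-O-[(R)-2-methylbutanoyl], 2β-OAc, 3β-[(S)-1-acetoxyethyl], 4β-[(S)-2-methyloxiran-2-yl], 5α-O-[(R)-2-methylbutanoyl], 6α-O-[(2E,4S)-4-hydroxy-3-methylpent-2-enoyl] | C=C1[C@@H]2[C@H](OC(=O)[C@H](C)CC)[C@H](OC(C)=O)[C@H]([C@H](C)OC(C)=O)[C@H]2[C@H]([C@@]2(C)CO2)[C@@H](OC(=O)[C@H](C)CC)[C@H]1OC(=O)/C=C(\C)[C@H](C)O | target

Total step count: 34. Longest linear sequence: 27 steps (steps 1–4, 6, 7 and 14–34).

Steps most likely to fail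

Step 28. The aldehyde-derived ketyl may be reduced on to the alcohol or dimerize before it adds to the nitrile, and the metallated imine may lose the β-acetate. The fallback makes the same bond by a pinacol closure; it sets out from 38 and returns at 44. Alcohol 38 is desilylated with buffered TBAF to the diol F1, which is oxidized with Dess–Martin periodinane to the dialdehyde F2. SmI2 in THF–t-BuOH at −78 °C should close F2 to the cis-diol F3, with both hydroxyls on the α-face, away from the C3 side chain. The dibutylstannylene acetal of F3 (Bu2SnO) is then oxidized with N-bromosuccinimide, which should take the pseudo-axial C2 oxygen and give ketol 44.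

Step 14. Bond formation between the two branched carbons C3a and C4 may be slow, so that the Lewis acid desilylates the diene or cleaves the dioxolane first. The fallback replaces the chelated imide by a smaller enal under catalyst control; it sets out from 7 and returns at 25. Aldehyde 7 is olefinated with (triphenylphosphoranylidene)acetaldehyde to the enal F4 and acetylated to F5. F5 and diene 19 are joined at −78 °C with a triflimide-activated chiral oxazaborolidinium catalyst, whose antipode is chosen by correlation with 25, to give the aldehyde F6. NaBH4 reduces F6 to 25.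

Step 29. At the hindered α-keto carbinol the activated intermediate may eliminate or the product may epimerize at C1 instead of undergoing clean displacement. The fallback separates activation from displacement; it sets out from 44 and returns at 45. Ketol 44 is converted with Tf2O and pyridine at −40 °C into the triflate F7, which is displaced with inversion by cesium (R)-2-methylbutanoate (from 28 and Cs2CO3) and 18-crown-6 in toluene to give 45.

Further compounds

F1 | step 28 | diol: as 38 with 7aβ-CH2OH | C=C1[C@H](CO)[C@@H]([C@H](CO)[C@H](C)OC(C)=O)[C@H]([C@@]2(C)CO2)[C@@H](OC(=O)[C@H](C)CC)[C@H]1OC(=O)OCC=C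
F2 | step 28 | dialdehyde from F1 | C=C1[C@H](C=O)[C@@H]([C@H](C=O)[C@H](C)OC(C)=O)[C@H]([C@@]2(C)CO2)[C@@H](OC(=O)[C@H](C)CC)[C@H]1OC(=O)OCC=C
F3 | step 28 | trans-hydrindane 1α,2α-diol (otherwise as 44) | C=C1[C@@H]2[C@@H](O)[C@@H](O)[C@H]([C@H](C)OC(C)=O)[C@H]2[C@H]([C@@]2(C)CO2)[C@@H](OC(=O)[C@H](C)CC)[C@H]1OC(=O)OCC=C
F4 | step 14 | (2E,4R,5S)-5-hydroxy-4-{[(4-methoxybenzyl)oxy]methyl}hex-2-enal | O=C/C=C/[C@H](COCc1ccc(OC)cc1)[C@H](C)O
F5 | step 14 | (2E,4R,5S)-5-acetoxy-4-{[(4-methoxybenzyl)oxy]methyl}hex-2-enal | O=C/C=C/[C@H](COCc1ccc(OC)cc1)[C@H](C)OC(C)=O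
F6 | step 14 | Diels–Alder adduct as 24 with 7aβ-CHO | CC(C)(C)[Si](C)(C)O[C@@H]1[C@H](C=O)[C@@H]([C@H](COCc2ccc(OC)cc2)[C@H](C)OC(C)=O)[C@H]([C@@]2(C)COC(C)(C)O2)C=C1
F7 | step 29 | 1α-trifluoromethanesulfonate of 44 | C=C1[C@@H]2[C@@H](OS(=O)(=O)C(F)(F)F)C(=O)[C@H]([C@H](C)OC(C)=O)[C@H]2[C@H]([C@@]2(C)CO2)[C@@H](OC(=O)[C@H](C)CC)[C@H]1OC(=O)OCC=C
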